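## The problem

The target 44 is a cembranolide: a fourteen-membered carbocycle (C1–C14) fused trans across C1/C14 to an α-methylene-γ-butyrolactone (C15 α-carbon, C16 carbonyl, C17 exocyclic methylene). The ring carries a trisubstituted (3S,4S)-epoxide, a secondary allylic hydroperoxide at C7 (R) beside an exocyclic C8=C19 methylene, an E-trisubstituted C11=C12 olefin, and an acetate at C13 (S) next to the lactone oxygen on C14 (R). C1, C13 and C14 are contiguous, so a C14 centre taken from the chiral pool can set C1 through the five-membered ring and C13 through Felkin–Anh addition to a C13 aldehyde. The epoxide and C7 are too far away for this: the epoxide needs reagent control, and C7 can only rely on the conformation of the macrocycle. The hydroperoxide will not survive reductants, phosphines, bases or low-valent metals. The methylene lactone is a Michael acceptor towards every carbanion a fragment coupling would use. The epoxide is acid-labile, and the aldehyde needed for ring closure is α-oxygenated and epimerizable. The hydroperoxide/exocyclic-methylene pair at C7/C8/C19 is the product pattern of a singlet-oxygen ene reaction on an E-C7=C8 olefin, so the most fragile group can be put in last. The feature that makes the key step possible lies in the lactone: C1 (β-carbon) carries C2 and C15 (α-carbon) carries C17, with C2 trans to the C14 substituent. That is the substitution pattern of a butenolide that has taken a nucleophile at its β-carbon and an electrophile at its α-carbon.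

## Retrosynthesis

**44 ⇒ 43.** The C7–O bond is cut and the C8=C19 double bond returned to C7=C8 (ene retron). Carrying oxygen at C7 through the synthesis would put a leaving group β to the C6 carbanion used for fragment union, and no peroxide would survive sodium amalgam or CrCl2. The precursor 43 has one stereocentre fewer and no peroxide. The forward reaction must react at C7=C8 only, abstract a C19 hydrogen in preference to a C6 hydrogen, and attack the right face.

**43 ⇒ 41 ⇒ 40.** The C15=C17 double bond is traced to the Mannich base 41 (quaternization and elimination) and the acetate to the C13 alcohol 40. The free methylene lactone could not pass through sulfonyl carbanions or dissolving-metal steps. The dimethylaminomethyl group is inert there, and its carbon C17 is already in place.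

**40 ⇒ 39 ⇒ 37.** The C6 hydrogen of 40 replaces a phenylsulfonyl group (39), and the ring is opened at C12–C13 to the iodo aldehyde 37 (Nozaki–Hiyama–Kishi reaction). This bond is chosen because it lies next to C14, so the new C13 carbinol can be set by Felkin–Anh control, and the vinyl iodide fixes the E geometry of C11=C12. Closing at C5–C6 instead would expose the lactone to strong base under high dilution. The sulfone stays on through the closure because no reductive desulfonylation spares a vinyl iodide.

**37 ⇒ 36 ⇒ 35 ⇒ 22 + 33.** After adjusting the oxidation level at C13 (36, 35), the C5–C6 bond is cut between the epoxy iodide 22 and the allylic sulfone 33. This divides the seco chain into two pieces of similar size and places the carbanion on the fragment without a lactone. The forward step needs SN2 displacement at C5, a primary carbon flanked by the oxirane, to outrun attack of the sulfonyl carbanion on the lactone.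

**22 ⇒ 21 ⇒ 20 ⇒ 19.** The iodide comes from the epoxy alcohol 21, and 21 from Sharpless epoxidation of the E-allylic alcohol 20, released from its silyl ether 19. The C5 oxygen serves twice, first to direct the epoxidation and then as the leaving group.

**19 ⇒ 18 ⇒ 8 + 14 + 15.** Reductive removal of the C2 sulfone leads back to 18, which is disconnected at C1–C2 and C15–C17 into the (R)-butenolide 8, the allylic sulfone 14 and the iminium salt 15. Both bonds form in one flask on a chiral-pool ring, and C1 is set by the C14 substituent. A stepwise build-up of the lactone (Alternatives 2 and 3) forms fewer skeletal bonds per operation.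

**8 ⇒ 6 ⇒ 3 ⇒ 1 and 14 ⇒ 12 ⇒ 11 ⇒ 9 + 10.** The butenolide comes from the commercial (R)-lactone 1 by silylation and selenoxide dehydrogenation. The sulfone comes from prenyl bromide 9 and sodium benzenesulfinate 10 by E-selective allylic oxidation and silylation.

**33 ⇒ 32 ⇒ 31 ⇒ 29 ⇒ 27 ⇒ 26 ⇒ 23 + 24.** The sulfone 33 is made from bromide 32 and alcohol 31. The E-vinyl iodide comes from the methyl alkyne of 29 by hydrozirconation and iodination. The E-trisubstituted C7=C8 olefin comes from carboalumination of diyne 27, assembled from 1-(trimethylsilyl)propyne 23 and 1-bromobut-2-yne 24. Both olefin geometries follow from syn-additions to alkynes.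

## Roads not taken

**Alternative 1:** The same C12–C13 bond is closed, but from the ynal A1 with Ni(cod)2, a bulky N-heterocyclic carbene and Et3SiH, giving the silylated macrocycle A2.
- Merits: the alkyne is robust and installed early, no vinyl iodide or stoichiometric chromium is needed, and the syn-hydrometalative coupling gives the E olefin with the carbinol already protected. For the ring closure alone this road is at least as good as the chosen one. It would save the hydrozirconation step, and an alkyne would survive a desulfonylation before closure, which the vinyl iodide does not.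
- Weak points: the alkyne carries a methyl group on one side and a methylene on the other, so which alkyne carbon bonds to C13 depends only on ligand size and ring strain. The wrong mode gives a thirteen-membered ring with an exocyclic ethylidene. The C13 configuration next to the lactone oxygen is not predictable. A2 also lacks C17, so the methylene would have to be added by enolate chemistry on a macrocycle that holds an epoxide.
- Comparison: the chosen plan sets against it the fixed regiochemistry of a vinyl iodide, the known tolerance of CrCl2/NiCl2 for lactones, amines and epoxides, and a methylene carbon present in masked form from step 7 on.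

**Alternative 2:** The lactone is closed at C1–C15 by Rh2(OAc)4-mediated C–H insertion of the diazophosphonoacetate A3, giving the phosphono lactone A4.
- Merits: the ring and the trans C1/C14 relation arise together. The phosphonate is a better methylene precursor than the Mannich base: a Horner–Wadsworth–Emmons reaction with formaldehyde at the end needs only mild base, and no tertiary amine has to pass through an oxidation.
- Weak points: the inserting C–H bond is an unactivated methylene made electron-poor by the neighbouring acyloxy carbon. Only one skeletal bond is formed. A4 carries just a two-carbon stub at C1, so the C3=C4 olefin and the C5 alcohol still have to be built. The acidic phosphonoacetate proton would also quench the sulfonyl carbanion of the fragment coupling.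
- Comparison: the chosen plan forms two skeletal bonds in its key step and delivers C2–C5 with the E olefin in place. It pays for this with an amine that has to be carried through the Sharpless epoxidation (see step 10 and its fallback).

**Alternative 3:** The lactone is built last, by cyclocarbonylation of the macrocyclic homopropargylic alcohol A5 with PdCl2, thiourea and CO to the methylene lactone A6 (C15–C16 and C16–O formed).
- Merits: the Michael acceptor appears complete in one late step, so no mask and no amine are needed, and a terminal alkyne is inert to sulfone and chromium chemistry. In handling the methylene lactone this road is better than the chosen one.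
- Weak points: the anti relation of C1 and C14 must come from open-chain chemistry, and the C13 and C14 oxygens must be differentiated. The macrocycle must close without the lactone as a conformational anchor. Divalent palladium, CO and the HCl formed in the catalytic cycle meet an acid-labile trisubstituted epoxide and two trisubstituted olefins on the most advanced intermediate.
- Comparison: the chosen plan sets C1 on a five-membered ring, where facial bias is dependable, and keeps transition metals away from the epoxide until the chromium step.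

Key step: step 7

Remark on the chemistry: atom labels C1–C20 follow cembrane numbering of the target; the sulfonyl-bearing carbons C2 (in 18) and C6 (in 35–39) are carried as epimer mixtures because both become CH2.

## Route

Step 1
Reactants: 1 (R)-5-(hydroxymethyl)dihydrofuran-2(3H)-one; 2 tert-butyldiphenylsilyl chloride
Product: 3 (R)-5-[(tert-butyldiphenylsilyloxy)methyl]dihydrofuran-2(3H)-one
Conditions: TBDPSCl, imidazole, DMF, 0 °C → rt
Reagents that add atoms: tert-butyldiphenylsilyl chloride, CC(C)(C)[Si](Cl)(c1ccccc1)c1ccccc1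
Why: Silylation of the primary alcohol; the TBDPS ether is chosen to outlast the later acid removal of a TBS ether and to shield one face of the butenolide in step 7.

Step 2
Reactants: 3 (R)-5-[(tert-butyldiphenylsilyloxy)methyl]dihydrofuran-2(3H)-one; 4 phenylselenenyl bromide
Product: 6 (5R)-5-[(tert-butyldiphenylsilyloxy)methyl]-3-(phenylselanyl)dihydrofuran-2(3H)-one (C3 epimers), via lactone lithium enolate 5 (not isolated)
Conditions: LiN(i-Pr)2, THF, −78 °C; then PhSeBr, −78 °C
Reagents that add atoms: phenylselenenyl bromide, Br[Se]c1ccccc1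
Why: α-Selenenylation of the kinetic lactone enolate; the new C3 centre is lost in step 3, so its configuration does not matter.

Step 3
Reactants: 6 (5R)-5-[(tert-butyldiphenylsilyloxy)methyl]-3-(phenylselanyl)dihydrofuran-2(3H)-one
Product: 8 (R)-5-[(tert-butyldiphenylsilyloxy)methyl]furan-2(5H)-one, via selenoxide 7 (not isolated)
Conditions: 30% H2O2, pyridine, CH2Cl2, 0 °C → rt
Reagents that add atoms: none
Why: Selenoxide syn-elimination; the only syn β-hydrogens are on C4, so the endocyclic butenolide forms and the C5 stereocentre is untouched.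

Step 4
Reactants: 9 1-bromo-3-methylbut-2-ene (prenyl bromide); 10 sodium benzenesulfinate
Product: 11 (3-methylbut-2-en-1-yl)sulfonylbenzene
Conditions: DMF, rt
Reagents that add atoms: sodium benzenesulfinate, [Na+].[O-]S(=O)c1ccccc1
Why: SN2 S-alkylation of the sulfinate by a primary allylic bromide.

Step 5
Reactants: 11 (3-methylbut-2-en-1-yl)sulfonylbenzene
Product: 12 (E)-2-methyl-4-(phenylsulfonyl)but-2-en-1-ol
Conditions: SeO2 (cat.), t-BuOOH, salicylic acid (cat.), CH2Cl2, rt
Reagents that add atoms: selenium dioxide, O=[Se]=O (oxygen carrier); tert-butyl hydroperoxide, CC(C)(C)OO (terminal oxidant)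
Why: Selenium dioxide allylic oxidation (ene reaction then [2,3]-shift) attacks the E-methyl group at the more substituted olefin terminus, giving the E-allylic alcohol; conversion is stopped before enal formation becomes significant.

Step 6
Reactants: 12 (E)-2-methyl-4-(phenylsulfonyl)but-2-en-1-ol; 13 tert-butyldimethylsilyl chloride
Product: 14 (E)-tert-butyldimethyl{[2-methyl-4-(phenylsulfonyl)but-2-en-1-yl]oxy}silane
Conditions: TBSCl, imidazole, DMF, rt
Reagents that add atoms: tert-butyldimethylsilyl chloride, CC(C)(C)[Si](C)(C)Cl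
Why: Silylation; TBS is chosen because it can later be removed beside the TBDPS ether.

Step 7
Reactants: 14 (E)-tert-butyldimethyl{[2-methyl-4-(phenylsulfonyl)but-2-en-1-yl]oxy}silane; 8 (R)-5-[(tert-butyldiphenylsilyloxy)methyl]furan-2(5H)-one; 15 N,N-dimethylmethyleneiminium iodide (Eschenmoser's salt)
Product: 18 (3S,4R,5R)-4-[(E)-4-(tert-butyldimethylsilyloxy)-3-methyl-1-(phenylsulfonyl)but-2-en-1-yl]-5-[(tert-butyldiphenylsilyloxy)methyl]-3-[(dimethylamino)methyl]dihydrofuran-2(3H)-one (C2 epimers), via lithiated sulfone 16 (not isolated), via lactone lithium enolate 17 (not isolated)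
Conditions: n-BuLi, THF/HMPA, −78 °C; 8, −78 °C; then Me2N=CH2+ I− (15), −78 → −20 °C
Reagents that add atoms: N,N-dimethylmethyleneiminium iodide, C=[N+](C)C.[I-]
Why: Deprotonation of 14 gives the sulfonyl-stabilised allyl anion 16, which in THF/HMPA adds as a solvent-separated ion pair in 1,4-fashion through its α-carbon (C2) to C1 of the butenolide, and the lactone enolate 17 is then captured at C15 by the iminium ion in a Mannich reaction. The closest known reaction type is the tandem conjugate addition–enolate trapping of 5-(alkoxymethyl)butenolides with sulfur-stabilised carbanions, combined with aminomethylation of lactone enolates by Eschenmoser's salt. No ring closes; the C1–C2 and C15–C17 bonds are formed. C1 is set by the C14 silyloxymethyl group, which blocks one face of the flat five-membered ring so that the carbanion enters anti to it. C15 is set by the new C1 substituent, which sends the iminium ion to the opposite face and gives the trans,trans lactone; C2 is not controlled and is erased in step 8. The step needs 1,4- over 1,2-addition and α- over γ-attack, which HMPA and the fully substituted γ-carbon of 16 secure. It also needs the kinetic enolate to be trapped before it is quenched by the more acidic C2–H of the adduct, which exactly one equivalent of base, low temperature and an excess of finely divided iminium salt are meant to secure.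

Step 8
Reactants: 18 the C2-sulfonyl Mannich lactone
Product: 19 (3S,4R,5R)-4-[(E)-4-(tert-butyldimethylsilyloxy)-3-methylbut-2-en-1-yl]-5-[(tert-butyldiphenylsilyloxy)methyl]-3-[(dimethylamino)methyl]dihydrofuran-2(3H)-one
Conditions: 6% Na/Hg, Na2HPO4, MeOH/THF, −20 °C
Reagents that add atoms: none
Why: Reductive desulfonylation with buffered sodium amalgam; the allyl anion is protonated at the less substituted terminus C2, which keeps the trisubstituted E olefin, and lactone, amine and silyl ethers are inert in the cold; olefin isomers are not allylic alcohols after step 9 and would be removed after step 10.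

Step 9
Reactants: 19 the bis-silyl ether
Product: 20 (3S,4R,5R)-5-[(tert-butyldiphenylsilyloxy)methyl]-3-[(dimethylamino)methyl]-4-[(E)-4-hydroxy-3-methylbut-2-en-1-yl]dihydrofuran-2(3H)-one
Conditions: camphorsulfonic acid (1.2 equiv), MeOH/CH2Cl2, 0 °C
Reagents that add atoms: none
Why: Acid-catalysed methanolysis cleaves the primary allylic TBS ether much faster than the TBDPS ether; more than one equivalent of acid is needed because the amine takes up the first.

Step 10
Reactants: 20 the E-allylic alcohol
Product: 21 (3S,4R,5R)-5-[(tert-butyldiphenylsilyloxy)methyl]-3-[(dimethylamino)methyl]-4-{[(2S,3S)-3-(hydroxymethyl)-3-methyloxiran-2-yl]methyl}dihydrofuran-2(3H)-one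
Conditions: Ti(OiPr)4, L-(+)-diethyl tartrate, t-BuOOH, 4 Å molecular sieves, CH2Cl2, −25 °C
Reagents that add atoms: tert-butyl hydroperoxide, CC(C)(C)OO
Why: Sharpless asymmetric epoxidation; the L-(+)-tartrate complex delivers oxygen to the face that gives (2S,3S)-epoxy alcohols from E-2-methyl-2-alken-1-ols, which is the (3S,4S)-epoxide of the target, and this reagent control overrides the distant lactone centres; oxygen transfer within the titanium-bound allylic alkoxide should be faster than intermolecular N-oxidation of the amine.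

Step 11
Reactants: 21 the epoxy alcohol
Product: 22 (3S,4R,5R)-5-[(tert-butyldiphenylsilyloxy)methyl]-3-[(dimethylamino)methyl]-4-{[(2S,3R)-3-(iodomethyl)-3-methyloxiran-2-yl]methyl}dihydrofuran-2(3H)-one
Conditions: I2, PPh3, imidazole, CH2Cl2, 0 °C
Reagents that add atoms: iodine, II
Why: Appel-type iodination of the primary alcohol under neutral conditions leaves the epoxide intact (the descriptor change at the oxirane carbon is formal); the iodide is used at once to avoid self-quaternization by the amine.

Step 12
Reactants: 23 trimethyl(prop-1-yn-1-yl)silane; 24 1-bromobut-2-yne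
Product: 26 hepta-1,5-diyn-1-yl(trimethyl)silane, via lithiated silylpropyne 25 (not isolated)
Conditions: n-BuLi, THF, −20 °C; then 24, −78 °C → rt
Reagents that add atoms: none
Why: Propargylic lithiation of the silylpropyne and SN2 alkylation by the propargylic bromide; the silyl group blocks the alkyne terminus and directs C–C bond formation to the propargylic carbon.

Step 13
Reactants: 26 hepta-1,5-diyn-1-yl(trimethyl)silane
Product: 27 hepta-1,5-diyne
Conditions: K2CO3, MeOH, rt
Reagents that add atoms: none
Why: Methoxide-mediated protodesilylation of the alkynylsilane; the volatile diyne is carried on as a solution.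

Step 14
Reactants: 27 hepta-1,5-diyne
Product: 29 (E)-3-methyloct-2-en-6-yn-1-ol, via alkenylalane 28 (not isolated)
Conditions: AlMe3, Cp2ZrCl2 (cat.), CH2Cl2, 0 °C → rt; then n-BuLi, THF, −78 °C; (CH2O)n, → rt
Reagents that add atoms: trimethylaluminium, C[Al](C)C; paraformaldehyde (as formaldehyde), C=O
Why: Negishi carboalumination adds methyl and aluminium syn across the terminal alkyne with aluminium on the terminal carbon, the internal alkyne reacting far more slowly; the derived alanate attacks formaldehyde with retention, so the E-trisubstituted C7=C8 olefin follows from the mechanism.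

Step 15
Reactants: 29 (E)-3-methyloct-2-en-6-yn-1-ol
Product: 31 (2E,6E)-7-iodo-3-methylocta-2,6-dien-1-ol, via alkenylzirconocene 30 (not isolated)
Conditions: Cp2Zr(H)Cl (excess), THF, rt → 50 °C; then I2, 0 °C
Reagents that add atoms: iodine, II
Why: Hydrozirconation is a syn addition; with excess reagent and gentle warming the regioisomers equilibrate to the one with zirconium on the methyl-bearing carbon, and iodinolysis with retention gives the E-2-iodo-2-alkene; the hydroxyl consumes one equivalent of hydride and the trisubstituted olefin is inert.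

Step 16
Reactants: 31 (2E,6E)-7-iodo-3-methylocta-2,6-dien-1-ol
Product: 32 (2E,6E)-1-bromo-7-iodo-3-methylocta-2,6-diene
Conditions: CBr4, PPh3, CH2Cl2, 0 °C
Reagents that add atoms: carbon tetrabromide, BrC(Br)(Br)Br
Why: Appel bromination of a primary allylic alcohol without allylic shift; the vinyl iodide is inert.

Step 17
Reactants: 32 (2E,6E)-1-bromo-7-iodo-3-methylocta-2,6-diene; 10 sodium benzenesulfinate
Product: 33 [(2E,6E)-7-iodo-3-methylocta-2,6-dien-1-yl]sulfonylbenzene
Conditions: DMF, rt
Reagents that add atoms: sodium benzenesulfinate, [Na+].[O-]S(=O)c1ccccc1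
Why: SN2 S-alkylation of the sulfinate at the primary allylic bromide; the vinyl iodide is untouched.

Step 18
Reactants: 33 [(2E,6E)-7-iodo-3-methylocta-2,6-dien-1-yl]sulfonylbenzene; 22 the epoxy iodide
Product: 35 (3S,4R,5R)-5-[(tert-butyldiphenylsilyloxy)methyl]-3-[(dimethylamino)methyl]-4-({(2S,3S)-3-[(3E,7E)-8-iodo-4-methyl-2-(phenylsulfonyl)nona-3,7-dien-1-yl]-3-methyloxiran-2-yl}methyl)dihydrofuran-2(3H)-one (C6 epimers), via lithiated iodo sulfone 34 (not isolated)
Conditions: LiN(SiMe3)2, THF/HMPA, −78 °C; then 22, −78 → −30 °C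
Reagents that add atoms: none
Why: Alkylation of a lithiated allylic sulfone at its α-carbon (C6) by a primary iodide forms C5–C6; the amide base is used because an alkyllithium would exchange the vinyl iodide, the oxirane ties back the substituents next to C5 so the displacement is not neopentyl-like, and in the presence of HMPA at low temperature alkylation should outrun addition to the lactone carbonyl.

Step 19
Reactants: 35 the seco silyl ether
Product: 36 the corresponding C13 primary alcohol, (3S,4R,5R)-5-(hydroxymethyl) lactone (C6 epimers)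
Conditions: Bu4NF, AcOH, THF, 0 °C → rt
Reagents that add atoms: none
Why: Fluoride desilylation buffered with acetic acid, so that neither the acidic sulfone α-hydrogen nor the lactone meets basic fluoride; the γ-lactone remains the preferred ring size.

Step 20
Reactants: 36 the seco alcohol
Product: 37 (2R,3R,4S)-4-[(dimethylamino)methyl]-3-({(2S,3S)-3-[(3E,7E)-8-iodo-4-methyl-2-(phenylsulfonyl)nona-3,7-dien-1-yl]-3-methyloxiran-2-yl}methyl)-5-oxotetrahydrofuran-2-carbaldehyde (C6 epimers)
Conditions: Dess–Martin periodinane, pyridine, CH2Cl2, 0 °C → rt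
Reagents that add atoms: none
Why: Buffered Dess–Martin oxidation tolerates the tertiary amine, epoxide and vinyl iodide; the α-oxygenated aldehyde is used crude to avoid epimerization at C14.

Step 21
Reactants: 37 the iodo aldehyde
Product: 39 (1R,3S,4S,13S,14R,15S,7E,11E)-17-(dimethylamino)-3,4-epoxy-13-hydroxy-6-(phenylsulfonyl)cembra-7,11-dien-16,14-olide (C6 epimers), via alkenylchromium dichloride 38 (not isolated)
Conditions: CrCl2 (excess), NiCl2 (cat.), degassed DMSO/THF, rt, slow addition (final ca. 0.003 M)
Reagents that add atoms: none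
Why: Nozaki–Hiyama–Kishi reaction: nickel-catalysed formation of the alkenylchromium species with retention of olefin geometry, then addition to the aldehyde, closing the fourteen-membered ring at C12–C13 under high dilution; attack anti to the C14–O bond (polar Felkin–Anh) should give the 13,14-anti, that is 13S, alcohol; the reagent tolerates lactone, epoxide, amine and sulfone.

Step 22
Reactants: 39 the macrocyclic allylic sulfone
Product: 40 (1R,3S,4S,13S,14R,15S,7E,11E)-17-(dimethylamino)-3,4-epoxy-13-hydroxycembra-7,11-dien-16,14-olide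
Conditions: 6% Na/Hg, Na2HPO4, MeOH/THF, −20 °C
Reagents that add atoms: none
Why: Reductive desulfonylation as in step 8, now possible because the vinyl iodide has been consumed; protonation of the allyl anion at C6 keeps the E-C7=C8 olefin, and methanol should quench the anion faster than it can attack the fully substituted oxirane carbon.

Step 23
Reactants: 40 the macrocyclic C13 alcohol
Product: 41 (1R,3S,4S,13S,14R,15S,7E,11E)-13-acetoxy-17-(dimethylamino)-3,4-epoxycembra-7,11-dien-16,14-olide
Conditions: Ac2O, pyridine, DMAP (cat.), CH2Cl2, 0 °C → rt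
Reagents that add atoms: acetic anhydride, CC(=O)OC(C)=O
Why: DMAP-catalysed acetylation of the secondary allylic alcohol with retention at C13.

Step 24
Reactants: 41 the Mannich-base acetate
Product: 43 (1R,3S,4S,13S,14R,7E,11E)-13-acetoxy-3,4-epoxycembra-7,11,15(17)-trien-16,14-olide, via trimethylammonium iodide 42 (not isolated)
Conditions: MeI, THF, rt; evaporate; then NaHCO3, H2O/CH2Cl2, rt
Reagents that add atoms: none
Why: Exhaustive N-methylation followed by E1cB loss of trimethylamine from the β-ammonio lactone unmasks the α-methylene group and removes the C15 stereocentre; epoxide and acetate are inert to methyl iodide and bicarbonate.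

Step 25
Reactants: 43 the triene lactone
Product: 44 (1R,3S,4S,7R,13S,14R,11E)-13-acetoxy-3,4-epoxy-7-hydroperoxycembra-8(19),11,15(17)-trien-16,14-olide (target)
Conditions: O2, hν (visible), tetraphenylporphyrin (cat.), CH2Cl2, −20 °C
Reagents that add atoms: oxygen, O=O
Why: Schenck ene reaction of singlet oxygen at C7=C8, the only electron-rich olefin (C11=C12 is deactivated by the allylic acetate and the methylene lactone is electron-poor); oxygen bonds to C7 and a C19 hydrogen is abstracted on the more substituted side of the E olefin, moving the double bond to C8=C19; attack on the exposed outer face of the ring olefin is expected to set C7, and the 7R isomer would be separated from its epimer and from the 8-hydroperoxy-6-ene isomer by HPLC without reductive work-up.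

## Compound list

1 | (R)-5-(hydroxymethyl)dihydrofuran-2(3H)-one | O=C1CC[C@H](CO)O1 | starting material
2 | tert-butyldiphenylsilyl chloride | CC(C)(C)[Si](Cl)(c1ccccc1)c1ccccc1 | starting material
3 | (R)-5-[(tert-butyldiphenylsilyloxy)methyl]dihydrofuran-2(3H)-one | O=C1CC[C@H](CO[Si](c2ccccc2)(c2ccccc2)C(C)(C)C)O1 | intermediate
4 | phenylselenenyl bromide | Br[Se]c1ccccc1 | starting material
5 | lithium enolate of 3 | [Li+].[O-]C1=CC[C@H](CO[Si](c2ccccc2)(c2ccccc2)C(C)(C)C)O1 | intermediate
6 | (5R)-5-[(tert-butyldiphenylsilyloxy)methyl]-3-(phenylselanyl)dihydrofuran-2(3H)-one, C3 epimers | O=C1C([Se]c2ccccc2)C[C@H](CO[Si](c2ccccc2)(c2ccccc2)C(C)(C)C)O1 | intermediate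
7 | selenoxide of 6 | O=C1C([Se](=O)c2ccccc2)C[C@H](CO[Si](c2ccccc2)(c2ccccc2)C(C)(C)C)O1 | intermediate
8 | (R)-5-[(tert-butyldiphenylsilyloxy)methyl]furan-2(5H)-one | O=C1C=C[C@H](CO[Si](c2ccccc2)(c2ccccc2)C(C)(C)C)O1 | intermediate
9 | 1-bromo-3-methylbut-2-ene (prenyl bromide) | CC(C)=CCBr | starting material
10 | sodium benzenesulfinate | [Na+].[O-]S(=O)c1ccccc1 | starting material
11 | (3-methylbut-2-en-1-yl)sulfonylbenzene | CC(C)=CCS(=O)(=O)c1ccccc1 | intermediate
12 | (E)-2-methyl-4-(phenylsulfonyl)but-2-en-1-ol | O=S(=O)(C/C=C(\C)CO)c1ccccc1 | intermediate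
13 | tert-butyldimethylsilyl chloride | CC(C)(C)[Si](C)(C)Cl | starting material
14 | (E)-tert-butyldimethyl{[2-methyl-4-(phenylsulfonyl)but-2-en-1-yl]oxy}silane | O=S(=O)(C/C=C(\C)CO[Si](C)(C)C(C)(C)C)c1ccccc1 | intermediate
15 | N,N-dimethylmethyleneiminium iodide (Eschenmoser's salt) | C=[N+](C)C.[I-] | starting material
16 | lithiated sulfone from 14 (carbanion at C2) | [Li+].O=S(=O)([CH-]/C=C(\C)CO[Si](C)(C)C(C)(C)C)c1ccccc1 | intermediate
17 | lithium enolate of the conjugate adduct (C1 R, C14 R, C2 epimers) | [Li+].[O-]C1=C[C@@H](C(S(=O)(=O)c2ccccc2)/C=C(\C)CO[Si](C)(C)C(C)(C)C)[C@H](CO[Si](c2ccccc2)(c2ccccc2)C(C)(C)C)O1 | intermediate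
18 | (3S,4R,5R)-4-[(E)-4-(tert-butyldimethylsilyloxy)-3-methyl-1-(phenylsulfonyl)but-2-en-1-yl]-5-[(tert-butyldiphenylsilyloxy)methyl]-3-[(dimethylamino)methyl]dihydrofuran-2(3H)-one, epimers at the sulfonyl carbon | CN(C)C[C@H]1C(=O)O[C@@H](CO[Si](c2ccccc2)(c2ccccc2)C(C)(C)C)[C@@H]1C(S(=O)(=O)c1ccccc1)/C=C(\C)CO[Si](C)(C)C(C)(C)C | intermediate
19 | (3S,4R,5R)-4-[(E)-4-(tert-butyldimethylsilyloxy)-3-methylbut-2-en-1-yl]-5-[(tert-butyldiphenylsilyloxy)methyl]-3-[(dimethylamino)methyl]dihydrofuran-2(3H)-one | CN(C)C[C@H]1C(=O)O[C@@H](CO[Si](c2ccccc2)(c2ccccc2)C(C)(C)C)[C@@H]1C/C=C(\C)CO[Si](C)(C)C(C)(C)C | intermediate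
20 | (3S,4R,5R)-5-[(tert-butyldiphenylsilyloxy)methyl]-3-[(dimethylamino)methyl]-4-[(E)-4-hydroxy-3-methylbut-2-en-1-yl]dihydrofuran-2(3H)-one | CN(C)C[C@H]1C(=O)O[C@@H](CO[Si](c2ccccc2)(c2ccccc2)C(C)(C)C)[C@@H]1C/C=C(\C)CO | intermediate
21 | (3S,4R,5R)-5-[(tert-butyldiphenylsilyloxy)methyl]-3-[(dimethylamino)methyl]-4-{[(2S,3S)-3-(hydroxymethyl)-3-methyloxiran-2-yl]methyl}dihydrofuran-2(3H)-one | CN(C)C[C@H]1C(=O)O[C@@H](CO[Si](c2ccccc2)(c2ccccc2)C(C)(C)C)[C@@H]1C[C@@H]1O[C@@]1(C)CO | intermediate
22 | (3S,4R,5R)-5-[(tert-butyldiphenylsilyloxy)methyl]-3-[(dimethylamino)methyl]-4-{[(2S,3R)-3-(iodomethyl)-3-methyloxiran-2-yl]methyl}dihydrofuran-2(3H)-one | CN(C)C[C@H]1C(=O)O[C@@H](CO[Si](c2ccccc2)(c2ccccc2)C(C)(C)C)[C@@H]1C[C@@H]1O[C@@]1(C)CI | intermediate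
23 | trimethyl(prop-1-yn-1-yl)silane | CC#C[Si](C)(C)C | starting material
24 | 1-bromobut-2-yne | CC#CCBr | starting material
25 | 3-(trimethylsilyl)prop-2-yn-1-yllithium | [Li+].[CH2-]C#C[Si](C)(C)C | intermediate
26 | hepta-1,5-diyn-1-yl(trimethyl)silane | CC#CCCC#C[Si](C)(C)C | intermediate
27 | hepta-1,5-diyne | CC#CCCC#C | intermediate
28 | (E)-dimethyl(2-methylhept-1-en-5-yn-1-yl)alane | CC#CCC/C(C)=C/[Al](C)C | intermediate
29 | (E)-3-methyloct-2-en-6-yn-1-ol | CC#CCC/C(C)=C/CO | intermediate
30 | alkenylzirconocene chloride from 29 (zirconium on the methyl-bearing alkyne carbon, hydroxyl held as zirconium alkoxide) | C/C(=C\CC/C(C)=C/CO[Zr](Cl)(C1C=CC=C1)C1C=CC=C1)[Zr](Cl)(C1C=CC=C1)C1C=CC=C1 | intermediate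
31 | (2E,6E)-7-iodo-3-methylocta-2,6-dien-1-ol | C/C(I)=C\CC/C(C)=C/CO | intermediate
32 | (2E,6E)-1-bromo-7-iodo-3-methylocta-2,6-diene | C/C(I)=C\CC/C(C)=C/CBr | intermediate
33 | [(2E,6E)-7-iodo-3-methylocta-2,6-dien-1-yl]sulfonylbenzene | C/C(I)=C\CC/C(C)=C/CS(=O)(=O)c1ccccc1 | intermediate
34 | lithiated sulfone from 33 (carbanion at C6) | [Li+].C/C(I)=C\CC/C(C)=C/[CH-]S(=O)(=O)c1ccccc1 | intermediate
35 | (3S,4R,5R)-5-[(tert-butyldiphenylsilyloxy)methyl]-3-[(dimethylamino)methyl]-4-({(2S,3S)-3-[(3E,7E)-8-iodo-4-methyl-2-(phenylsulfonyl)nona-3,7-dien-1-yl]-3-methyloxiran-2-yl}methyl)dihydrofuran-2(3H)-one, epimers at the sulfonyl carbon | CN(C)C[C@H]1C(=O)O[C@@H](CO[Si](c2ccccc2)(c2ccccc2)C(C)(C)C)[C@@H]1C[C@@H]1O[C@@]1(C)CC(S(=O)(=O)c1ccccc1)/C=C(\C)CC/C=C(\C)I | intermediate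
36 | (3S,4R,5R)-3-[(dimethylamino)methyl]-5-(hydroxymethyl)-4-({(2S,3S)-3-[(3E,7E)-8-iodo-4-methyl-2-(phenylsulfonyl)nona-3,7-dien-1-yl]-3-methyloxiran-2-yl}methyl)dihydrofuran-2(3H)-one, epimers at the sulfonyl carbon | CN(C)C[C@H]1C(=O)O[C@@H](CO)[C@@H]1C[C@@H]1O[C@@]1(C)CC(S(=O)(=O)c1ccccc1)/C=C(\C)CC/C=C(\C)I | intermediate
37 | (2R,3R,4S)-4-[(dimethylamino)methyl]-3-({(2S,3S)-3-[(3E,7E)-8-iodo-4-methyl-2-(phenylsulfonyl)nona-3,7-dien-1-yl]-3-methyloxiran-2-yl}methyl)-5-oxotetrahydrofuran-2-carbaldehyde, epimers at the sulfonyl carbon | CN(C)C[C@H]1C(=O)O[C@@H](C=O)[C@@H]1C[C@@H]1O[C@@]1(C)CC(S(=O)(=O)c1ccccc1)/C=C(\C)CC/C=C(\C)I | intermediate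
38 | alkenylchromium dichloride from 37 (chromium in place of iodine at C12) | CN(C)C[C@H]1C(=O)O[C@@H](C=O)[C@@H]1C[C@@H]1O[C@@]1(C)CC(S(=O)(=O)c1ccccc1)/C=C(\C)CC/C=C(\C)[Cr](Cl)Cl | intermediate
39 | (1R,3S,4S,13S,14R,15S,7E,11E)-17-(dimethylamino)-3,4-epoxy-13-hydroxy-6-(phenylsulfonyl)cembra-7,11-dien-16,14-olide, C6 epimers | CN(C)C[C@H]1C(=O)O[C@@H]2[C@@H]1C[C@@H]1O[C@@]1(C)CC(S(=O)(=O)c1ccccc1)/C=C(\C)CC/C=C(\C)[C@@H]2O | intermediate
40 | (1R,3S,4S,13S,14R,15S,7E,11E)-17-(dimethylamino)-3,4-epoxy-13-hydroxycembra-7,11-dien-16,14-olide | CN(C)C[C@H]1C(=O)O[C@@H]2[C@@H]1C[C@@H]1O[C@@]1(C)CC/C=C(\C)CC/C=C(\C)[C@@H]2O | intermediate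
41 | (1R,3S,4S,13S,14R,15S,7E,11E)-13-acetoxy-17-(dimethylamino)-3,4-epoxycembra-7,11-dien-16,14-olide | CN(C)C[C@H]1C(=O)O[C@@H]2[C@@H]1C[C@@H]1O[C@@]1(C)CC/C=C(\C)CC/C=C(\C)[C@@H]2OC(C)=O | intermediate
42 | trimethylammonium iodide of 41 | C[N+](C)(C)C[C@H]1C(=O)O[C@@H]2[C@@H]1C[C@@H]1O[C@@]1(C)CC/C=C(\C)CC/C=C(\C)[C@@H]2OC(C)=O.[I-] | intermediate
43 | (1R,3S,4S,13S,14R,7E,11E)-13-acetoxy-3,4-epoxycembra-7,11,15(17)-trien-16,14-olide | C=C1C(=O)O[C@@H]2[C@@H]1C[C@@H]1O[C@@]1(C)CC/C=C(\C)CC/C=C(\C)[C@@H]2OC(C)=O | intermediate
44 | (1R,3S,4S,7R,13S,14R,11E)-13-acetoxy-3,4-epoxy-7-hydroperoxycembra-8(19),11,15(17)-trien-16,14-olide (CNP0166375.2) | C=C1C(=O)O[C@@H]2[C@@H]1C[C@@H]1O[C@@]1(C)CC[C@@H](OO)C(=C)CC/C=C(\C)[C@@H]2OC(C)=O | target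

## Step count and least certain steps

Total: 25 steps. Longest linear sequence: 16 steps (steps 1–3, 7–11, 18–25).

**Step 7 (key step).** The most likely failure is proton transfer from the acidic C2–H of the adduct to the lactone enolate before the sparingly soluble iminium salt reacts. Aminomethylation would then occur at C2, or the adduct would revert by retro-Michael reaction on warming. Fallback, from 8 and 14 to 19: the conjugate addition is run alone and quenched with NH4Cl to give the Michael adduct F1. Buffered Na/Hg (as in step 8) gives the desulfonylated lactone F2. LiN(i-Pr)2 then forms its lithium enolate F3, now the only acidic site, and 15 aminomethylates it anti to the C1 side chain to give 19.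

**Step 10.** N-oxidation of the tertiary amine by the titanium peroxide may compete with epoxidation, followed by Cope elimination, or the amine may slow the catalyst by coordination. Fallback, from 20 to 21: the amine is removed first with MeI and then NaHCO3 (as in step 24), through the methiodide F4, to the methylene lactone F5. F5 is inert to the titanium/hydroperoxide system and is epoxidized under the same tartrate control to the epoxy alcohol F6. Dimethylamine in THF then adds back to the methylene group and returns 21, possibly with its C15 epimer F7, which serves equally because C15 is erased in step 24.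

**Step 18.** Displacement at C5 may be slow enough for the sulfonyl carbanion to add to the lactone carbonyl, or to transfer a proton to C15 so that the lactone enolate cyclizes onto C5. The product anion could also open the epoxide. Fallback, from 21 and 32 to 40:
- 21 is oxidized (Dess–Martin periodinane, pyridine) to the epoxy aldehyde F8.
- 32 and PPh3 give the phosphonium bromide F9, which NaN(SiMe3)2 converts to the ylide F10.
- Wittig reaction of F8 with F10 gives the diene F11 (C5=C6 as an E/Z mixture).
- Diimide (2-nitrobenzenesulfonyl hydrazide, Et3N) reduces only the disubstituted C5=C6 bond to give the seco silyl ether F12.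
- Bu4NF/AcOH gives the seco alcohol F13, and Dess–Martin oxidation the seco aldehyde F14.
- CrCl2/NiCl2, through the alkenylchromium species F15, gives 40 directly.

This route has no C6 sulfone and skips step 22.

**Step 21.** Intermolecular coupling may compete with ring closure, and the facial selectivity at C13 may be poor, since Felkin–Anh preference can be overridden by ring strain and the two C6 epimers may behave differently. Fallback, from the C13-epimeric mixture of 39 back to 39: Dess–Martin oxidation gives the macrocyclic enone F16. It is then reduced under chelation control (Zn(BH4)2), or with the matched enantiomer of the CBS oxazaborolidine and catecholborane, to the 13,14-anti alcohol 39.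

**Step 22.** Protonation of the allyl anion at C8 instead of C6 would move the double bond, E/Z integrity of C7=C8 may be lost, and the epoxide may open. The same concern applies in milder form to step 8. Fallback, from 39 to 40 with no new compound: desulfonylation through a π-allyl complex of zerovalent palladium (Pd(PPh3)4, NaBH4, THF/i-PrOH, 0 °C). Hydride is delivered to the less hindered terminus C6 and no free carbanion is formed.

**Step 25.** Abstraction of a C6 ring hydrogen instead of a C19 methyl hydrogen gives the 8-hydroperoxy-6-ene. Poor facial selectivity gives the C7 epimer, and the hydroperoxide may decompose on prolonged irradiation. Fallback, from 43 to 44: ene-type allylic chlorination of C7=C8 (N-chlorosuccinimide, cat. PhSeCl) puts chlorine on C7 and moves the double bond to C8=C19, giving the allylic chloride F17. Silver-assisted perhydrolysis (AgOCOCF3, anhydrous H2O2, Et2O, 0 °C) then gives 44. This fixes the site of oxygenation but not the C7 configuration, so the epimers would still need chromatographic separation.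

## Further compounds

F1 | step 7 | (4R,5R)-4-[(E)-4-(tert-butyldimethylsilyloxy)-3-methyl-1-(phenylsulfonyl)but-2-en-1-yl]-5-[(tert-butyldiphenylsilyloxy)methyl]dihydrofuran-2(3H)-one, sulfonyl-carbon epimers | O=C1C[C@@H](C(S(=O)(=O)c2ccccc2)/C=C(\C)CO[Si](C)(C)C(C)(C)C)[C@H](CO[Si](c2ccccc2)(c2ccccc2)C(C)(C)C)O1
F2 | step 7 | (4R,5R)-4-[(E)-4-(tert-butyldimethylsilyloxy)-3-methylbut-2-en-1-yl]-5-[(tert-butyldiphenylsilyloxy)methyl]dihydrofuran-2(3H)-one | O=C1C[C@@H](C/C=C(\C)CO[Si](C)(C)C(C)(C)C)[C@H](CO[Si](c2ccccc2)(c2ccccc2)C(C)(C)C)O1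
F3 | step 7 | lithium enolate of F2 | [Li+].[O-]C1=C[C@@H](C/C=C(\C)CO[Si](C)(C)C(C)(C)C)[C@H](CO[Si](c2ccccc2)(c2ccccc2)C(C)(C)C)O1
F4 | step 10 | trimethylammonium iodide of 20 | C[N+](C)(C)C[C@H]1C(=O)O[C@@H](CO[Si](c2ccccc2)(c2ccccc2)C(C)(C)C)[C@@H]1C/C=C(\C)CO.[I-]
F5 | step 10 | (4R,5R)-5-[(tert-butyldiphenylsilyloxy)methyl]-4-[(E)-4-hydroxy-3-methylbut-2-en-1-yl]-3-methylenedihydrofuran-2(3H)-one | C=C1C(=O)O[C@@H](CO[Si](c2ccccc2)(c2ccccc2)C(C)(C)C)[C@@H]1C/C=C(\C)CO
F6 | step 10 | (4R,5R)-5-[(tert-butyldiphenylsilyloxy)methyl]-4-{[(2S,3S)-3-(hydroxymethyl)-3-methyloxiran-2-yl]methyl}-3-methylenedihydrofuran-2(3H)-one | C=C1C(=O)O[C@@H](CO[Si](c2ccccc2)(c2ccccc2)C(C)(C)C)[C@@H]1C[C@@H]1O[C@@]1(C)CO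
F7 | step 10 | (3R)-epimer of 21 (C15 epimer) | CN(C)C[C@@H]1C(=O)O[C@@H](CO[Si](c2ccccc2)(c2ccccc2)C(C)(C)C)[C@@H]1C[C@@H]1O[C@@]1(C)CO
F8 | step 18 | epoxy aldehyde from 21 (C5 formyl on the oxirane carbon bearing the methyl group) | CN(C)C[C@H]1C(=O)O[C@@H](CO[Si](c2ccccc2)(c2ccccc2)C(C)(C)C)[C@@H]1C[C@@H]1O[C@@]1(C)C=O
F9 | step 18 | [(2E,6E)-7-iodo-3-methylocta-2,6-dien-1-yl]triphenylphosphonium bromide | C/C(I)=C\CC/C(C)=C/C[P+](c1ccccc1)(c1ccccc1)c1ccccc1.[Br-]
F10 | step 18 | [(2E,6E)-7-iodo-3-methylocta-2,6-dien-1-ylidene]triphenylphosphorane | C/C(I)=C\CC/C(C)=C/C=P(c1ccccc1)(c1ccccc1)c1ccccc1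
F11 | step 18 | Wittig diene (C5=C6 E/Z mixture, 7E, 11E) | CN(C)C[C@H]1C(=O)O[C@@H](CO[Si](c2ccccc2)(c2ccccc2)C(C)(C)C)[C@@H]1C[C@@H]1O[C@@]1(C)C=C/C=C(\C)CC/C=C(\C)I
F12 | step 18 | seco silyl ether without sulfone (C5–C6 saturated) | CN(C)C[C@H]1C(=O)O[C@@H](CO[Si](c2ccccc2)(c2ccccc2)C(C)(C)C)[C@@H]1C[C@@H]1O[C@@]1(C)CC/C=C(\C)CC/C=C(\C)I
F13 | step 18 | seco C13 alcohol without sulfone | CN(C)C[C@H]1C(=O)O[C@@H](CO)[C@@H]1C[C@@H]1O[C@@]1(C)CC/C=C(\C)CC/C=C(\C)I
F14 | step 18 | seco C13 aldehyde without sulfone | CN(C)C[C@H]1C(=O)O[C@@H](C=O)[C@@H]1C[C@@H]1O[C@@]1(C)CC/C=C(\C)CC/C=C(\C)I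
F15 | step 18 | alkenylchromium dichloride from F14 | CN(C)C[C@H]1C(=O)O[C@@H](C=O)[C@@H]1C[C@@H]1O[C@@]1(C)CC/C=C(\C)CC/C=C(\C)[Cr](Cl)Cl
F16 | step 21 | macrocyclic C13 enone (13-oxo analogue of 39, C6 epimers) | CN(C)C[C@H]1C(=O)O[C@@H]2[C@@H]1C[C@@H]1O[C@@]1(C)CC(S(=O)(=O)c1ccccc1)/C=C(\C)CC/C=C(\C)C2=O
F0 | step 22 | none | none
F17 | step 25 | 7-chloro-8(19)-ene analogue of 44 (C7 epimers) | C=C1C(=O)O[C@@H]2[C@@H]1C[C@@H]1O[C@@]1(C)CCC(Cl)C(=C)CC/C=C(\C)[C@@H]2OC(C)=O
A1 | alternative 1 | seco ynal: trans lactone with C13 aldehyde, (3S,4S)-epoxide, 7E olefin and methyl-capped C11≡C12 alkyne | O=C[C@@H]1OC(=O)C[C@H]1C[C@@H]1O[C@@]1(C)CC/C=C(\C)CCC#CC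
A2 | alternative 1 | 14-membered lactone with E-C11=C12 and C13 triethylsilyl ether | C1C(=O)O[C@@H]2[C@@H]1C[C@@H]1O[C@@]1(C)CC/C=C(\C)CC/C=C(\C)[C@@H]2O[Si](CC)(CC)CC
A3 | alternative 2 | C14 diazo(diethoxyphosphoryl)acetate of the pivaloyl/silyl-protected triol | CCOP(=O)(OCC)C(=[N+]=[N-])C(=O)O[C@@H](COC(=O)C(C)(C)C)CCCO[Si](c1ccccc1)(c1ccccc1)C(C)(C)C
A4 | alternative 2 | trans-4,5-disubstituted α-phosphono-γ-lactone (C15 epimers) | CCOP(=O)(OCC)C1C(=O)O[C@@H](COC(=O)C(C)(C)C)[C@@H]1CCO[Si](c1ccccc1)(c1ccccc1)C(C)(C)C
A5 | alternative 3 | macrocyclic C14 alcohol with C1 ethynyl group and C13 silyl ether | C#C[C@H]1C[C@@H]2O[C@@]2(C)CC/C=C(\C)CC/C=C(\C)[C@H](O[Si](C)(C)C(C)(C)C)[C@@H]1O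
A6 | alternative 3 | 14-membered α-methylene lactone with C13 tert-butyldimethylsilyl ether | C=C1C(=O)O[C@@H]2[C@@H]1C[C@@H]1O[C@@]1(C)CC/C=C(\C)CC/C=C(\C)[C@@H]2O[Si](C)(C)C(C)(C)C
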